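The earlier runs and the new flask are calculated from invented constants; the scatter is artificial.

Start with the easy step: divide each last reading by the starting material charged.

| flask | starting material | coupling partner | time |
|---|---|---|---|
| autumn | 0.120 M | 0.300 M |  |
| dawn | 0.0480 M | 0.228 M |  |
| winter | 0.120 M | 0.900 M |  |
| dusk | 0.240 M | 0.300 M |  |
| midnight | 0.0480 M | 0.120 M | 85 min |

- autumn run (time / min: [target] / M): 6.5: 0.0024; 20: 0.0125; 38: 0.0279; 59: 0.0384; 85: 0.0441
- dawn run (time / min: [target] / M): 6.5: 0.0014; 20: 0.0043; 38: 0.0095; 59: 0.0141; 85: 0.0171
- winter run (time / min: [target] / M): 6.5: 0.0053; 20: 0.0229; 38: 0.0406; 59: 0.0515; 85: 0.0561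
- dusk run (time / min: [target] / M): 6.5: 0.0039; 20: 0.0253; 38: 0.0531; 59: 0.0721; 85: 0.0816

(each reading ± 4 × 10⁻⁴ M)

- Overall: starting material + coupling partner -> target.
- Constant volume, constant temperature.
- An order is taken over about fifteen percent of the charge, up and down.

1. order of the initial rate in [coupling partner], near the charge of the autumn run, the rate being that where two percent of its starting material are target
2. order of the initial rate in [starting material], near the charge of the autumn run, the rate being that where two percent of its starting material are target (one fixed amount of target, the same in the runs compared)
3. target in the midnight run at 85 min, as a share of the starting material charged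

Draw dawn first, since midnight has the same starting material. Dawn climbs at 2.15 × 10⁻⁴ M/min over its first 20 min, then steepens to 2.89 × 10⁻⁴ M/min up to 38 min. It crosses half its last reading near 34.7 min, and its knee follows: the last stretch rises at 1.15 × 10⁻⁴ M/min. At 85 min dawn stands at 35.6% of its charge.

Now compare levels. Autumn ends at 36.8%, and dusk, with twice the starting material, at 34.0%. Winter, rich in coupling partner, ends at 46.7%. Dawn against winter gives 0.204 M for the dilution penalty, the rise in the reciprocal of the 85 min share per unit rise in the reciprocal of the charged [coupling partner].

Step from dawn to midnight with it. By the charge, starting material is the limiting reagent in midnight, and the penalty, as my own estimate, puts midnight's share at 85 min at 27.7%, or 0.0133 M of target.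

The forecast gives orders of 0.45 in [coupling partner] and 0.6 in [starting material], and 27% for midnight, with this among its grounds: “Doubling the starting material leaves the conversion-time curve nearly unchanged”. My estimate for midnight stands 0.70 percentage points above the forecast's.

The flask gives orders of 0.47 in [coupling partner] and 0.64 in [starting material], and midnight holds 26.6%, about a quarter of its starting material, as target at 85 min. Its steps are these:

    starting material → intermediate (0.02190 /min)
    intermediate + coupling partner → target (0.1716 /M/min)
    intermediate → side product (0.01290 /min)
    target → decomposed product (0.005880 /min)
    2 coupling partner → lost reagent (0.02046 /M/min)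

The path from target to decomposed product moves the readings by 22 scatter units, root mean square. Take the dilution penalty of 0.204 M from midnight's 26.6% to autumn's [coupling partner]: it gives 36.4%, and autumn, which entered neither end of the penalty, reads 36.8%.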